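# Proposed synthesis of CNP0130704.0 by elevenfold formyl-to-hydroxyl oxidation of an oligo(formylaryl) ether

## Analysis of the target

The target 38 is a linear chain of seven benzene rings joined by six diaryl ether oxygens and carrying eighteen free hydroxyls. It has no stereocentre, and the ether axes rotate freely. The rings are lettered A (2,4,6-trihydroxyphenyl end) to G (3,4,5-trihydroxyphenyl end). C1 of ring A carries its ether oxygen and C1 of rings B to G carries the oxygen that points towards ring A, so the ethers are A1–O–B1, B4–O–C1, C6–O–D1, D5–O–E1, E6–O–F1 and F4–O–G1. Every ether is lopsided: its carbon on the A side (A1, B4, C6, D5, E6, F4) is crowded by oxygenated neighbours (two, except D5 with one), whereas its carbon on the G side has at most one. The free polyphenol contains pyrogallol units (rings C, E, G), a catechol (ring D) and a phloroglucinol pattern (ring A). It is oxidised easily, above all in base, so it should appear only in the last step.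

The difficulty is twofold. Six ethers must be made between electron-rich, ortho-substituted rings, where metal-catalysed couplings are at their weakest, and eighteen oxygens must be placed without a long protecting-group sequence. The plan rests on one feature: twelve of the fifteen hydroxyls of rings A to F stand ortho or para to the crowded ether carbon of their own ring (A2, A4, A6; B3, B5; C3, C5; D4; E3, E5; F3, F5). Eleven of them, all except A4, can be carried as formyl groups. A formyl group ortho or para to a fluoride turns the crowded carbon into an electrophile for the unhindered phenol of the next ring, and it can later be exchanged for hydroxyl by aryl migration to oxygen. Two weak points follow from the structure and shape the route. The single formyl of ring D is a poor activator because two alkoxy groups are conjugated with it. Ether oxygens squeezed between two ortho substituents are twisted and donate less, which matters for the final oxidation.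

## Retrosynthetic reasoning

38 to 37. The seven O–methyl bonds at A4, C4, D3, E4, G3, G4 and G5 are cut. Methyl is the one group that survives organolithium reagents, carbonate, dilute acid and peracid. The forward step is a Lewis-acid demethylation that must leave the six diaryl ethers alone; they have no sp3 carbon on oxygen.

37 to 35 (through 36). Eleven aryl carbon–oxygen bonds are cut, each hydroxyl going back to a formyl group. These are the positions ortho or para to the crowded ether carbons, so the same substituent that is oxidised at the end makes the ethers accessible. The gain is that eleven oxygens appear in one operation and that the chain stays an oxidation-stable polyaldehyde until then. The forward reaction has to give aryl migration at every site.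

35 to 34 and 9, 34 (from 33) to 32 and 10, 32 (from 31) to 30 and 19. The ethers at A1, B4 and C6 are cut on the crowded side. The crowded carbon becomes a fluoride flanked by formyl groups, and the oxygen stays on the open carbon of the next ring as a phenol, so the hindered partner is never the nucleophile. Each incoming ring carries its own phenol as a methoxymethyl ether, removed with dilute acid before the next round. The forward reactions must run cold enough that aryloxy groups already sitting on activated carbons are not exchanged; fluoride leaves far faster than aryloxide from the same kind of ring.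

30 (from 29) to 28 and 25, and 28 (from 27) to 26 and 10. The ethers at E6 and F4 are cut in the same way. Ring G enters as the simple phenol 26, and rings D and E enter together as the block 25.

25 (from 24) to 23 and 22. The ether at D5 is the exception. Its fluoride has only the ring D formyl beside it, and that formyl is conjugated with the D3 methoxy and D1 oxygen, so displacement needs heat. At that temperature a growing chain would scramble its activated ethers. This bond is therefore made first, on small pieces, with the ring E formyls of 23 masked as dimethyl acetals so that the ring E fluoride is inert. Mild hydrolysis then restores the activation in 25.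

Monomers. 9 and 10 come from 8 by O-alkylation, and 8 from 7, 2 and 1 by two formylations ortho to fluorine. 19 and 23 come from 18, and 18 from 17, 12 and 11 by two formylations ortho to methoxy. A bulky silyl ether steers the metalations away from the phenol oxygen. 22 comes from 21 and 20 by exchange of one of two equivalent fluorides for methoxy.

## Alternatives that were turned down

Alternative 1: Ring A would be built last from acyclic pieces. Two carbon–carbon bonds of ring A are disconnected, so that A1 with its ether oxygen comes from the aryloxymalonate A1 and the other three ring carbons come from dimethyl 3-oxopentanedioate A2. In the forward step the dianion of A2 would be acylated by both ester groups of A1 and close the ring as the 2-aryloxyphloroglucinol diester A3. In its favour, the most crowded ether of ring A exists before the ring does, and the starting materials are cheap. On that single ether it is at least as safe as a fluoride displacement. Against it, the hydrogen between the two esters and the aryloxy group of A1 is acidic; the dianion would more likely deprotonate A1 than be acylated, and the resulting enolate is no acylating agent. Two ester groups must afterwards be removed from an air-sensitive phloroglucinol. It also addresses only one of six ethers; the benzyl ether in A3 merely marks the oxygen where the next crowded coupling would have to follow. The chosen route offers one bond-forming reaction for all six ethers and a single redox event at the end.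

Alternative 2: Ring C, the ring with five oxygens, would be made by ring expansion. The ring C bond between the carbon bearing the ring B ether and the carbon that will bear the ring D ether is disconnected. In the forward step, thermolysis of the squarate-derived cyclobutenone A4 opens the four-membered ring to a dienylketene that closes by 6π electrocyclisation and tautomerises to the hydroquinone A5 (a Moore-type rearrangement). This is a dependable thermal reaction, and on certainty of the ring C substitution pattern it is stronger than any substitution chemistry. Against it, A4 needs a (Z)-2-aryloxyvinyl metal reagent, which is prone to β-elimination of aryloxide, and its aryl part already contains the crowded A–B ether. The two hydroxyls of A5 must be told apart, and one of them, flanked by two oxygens and part of an oxidisable hydroquinone, must then be arylated with ring D. Ring E would need the whole sequence a second time. The chosen route spends two or three steps per ring, and no crowded phenol ever has to act as a nucleophile.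

Alternative 3: The chain would be joined convergently at ring D. Both ring D ether bonds are disconnected. In one pot the crowded ring C phenoxide of arm A8 would displace the para fluoride of 2,4,6-trifluorobenzaldehyde A6, and the ring E phenoxide of arm A9 would then displace one ortho fluoride, giving the heptamer A7. This is a 3 + 1 + 3 union with a shorter longest linear sequence, and it needs only one formyl-to-hydroxyl oxidation, which has direct precedent. On convergence and on confidence in the oxidation it is stronger than the chosen route. Against it, A8 and A9 each contain two of the crowded ethers, and nothing in the plan makes them; they would fall back on copper-mediated couplings of electron-rich, doubly ortho-substituted partners, which is the real problem of the target. Para against ortho selectivity with a hindered phenoxide and double arylation by the first arm are open questions as well. The chosen route extends the same addition–elimination logic to every ether, so no arm has to be made by a second method, at the price of a longer sequence and an oxidation of unprecedented extent.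

Key step: step 24

Assumption: 4-fluorophenol, 2-fluoro-4-methoxyphenol, 2,6-difluoro-4-hydroxybenzaldehyde and 3,4,5-trimethoxyphenol are taken as purchasable.

## Route

Step 1
Reactants: 1 4-fluorophenol
Product: 2 (4-fluorophenoxy)tri(propan-2-yl)silane
Conditions: TIPSCl, imidazole, DMF, rt
Reagents that add atoms: chlorotri(propan-2-yl)silane, CC(C)[Si](Cl)(C(C)C)C(C)C
Why: O-silylation of a phenol; the bulky, non-coordinating silyl ether shields both carbons next to oxygen, so later metalation goes to the carbons next to fluorine.

Step 2
Reactants: 2 (4-fluorophenoxy)tri(propan-2-yl)silane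
Product: 7 2-fluoro-5-{[tri(propan-2-yl)silyl]oxy}benzene-1,3-dicarbaldehyde, via aryllithium 3 (not isolated), via lithium amino alkoxide 4 (not isolated), via ring-lithiated amino alkoxide 5 (not isolated), via dilithium bis(amino alkoxide) 6 (not isolated)
Conditions: s-BuLi, THF, −78 °C; DMF (1 equiv), −78 °C; s-BuLi, TMEDA, −78 °C; DMF, −78 °C to rt; 1 M aq. HCl
Reagents that add atoms: N,N-dimethylformamide, CN(C)C=O
Why: Fluorine-directed ortho-lithiation and formylation, run twice in one flask. The first DMF adduct 4 persists as a tetrahedral lithium α-amino alkoxide (in situ protection of the aldehyde), so the second equivalent of base finds only the remaining hydrogen next to fluorine.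

Step 3
Reactants: 7 2-fluoro-5-{[tri(propan-2-yl)silyl]oxy}benzene-1,3-dicarbaldehyde
Product: 8 2-fluoro-5-hydroxybenzene-1,3-dicarbaldehyde
Conditions: TBAF, AcOH, THF, 0 °C
Reagents that add atoms: none
Why: Fluoride cleaves the silicon–oxygen bond; the acetic acid buffer keeps the product a neutral phenol, which cannot displace the activated fluoride of a second molecule.

Step 4
Reactants: 8 2-fluoro-5-hydroxybenzene-1,3-dicarbaldehyde
Product: 9 2-fluoro-5-methoxybenzene-1,3-dicarbaldehyde
Conditions: MeI (excess), K2CO3, MeCN, rt
Reagents that add atoms: iodomethane, CI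
Why: Williamson methylation; with excess iodomethane at room temperature, O-alkylation should outrun intermolecular fluoride displacement by the phenoxide.

Step 5
Reactants: 8 2-fluoro-5-hydroxybenzene-1,3-dicarbaldehyde
Product: 10 2-fluoro-5-(methoxymethoxy)benzene-1,3-dicarbaldehyde
Conditions: MOMCl, iPr2NEt, CH2Cl2, 0 °C
Reagents that add atoms: chloromethyl methyl ether, COCCl
Why: O-alkylation to a methoxymethyl ether, which is stable to carbonate, phenoxide and the fluoride set free in the couplings and is removed by dilute acid without touching aldehydes.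

Step 6
Reactants: 11 2-fluoro-4-methoxyphenol
Product: 12 (2-fluoro-4-methoxyphenoxy)tri(propan-2-yl)silane
Conditions: TIPSCl, imidazole, DMF, rt
Reagents that add atoms: chlorotri(propan-2-yl)silane, CC(C)[Si](Cl)(C(C)C)C(C)C
Why: O-silylation; the silyl ether again removes the phenol oxygen as a directing group and shields its neighbour.

Step 7
Reactants: 12 (2-fluoro-4-methoxyphenoxy)tri(propan-2-yl)silane
Product: 17 4-fluoro-2-methoxy-5-{[tri(propan-2-yl)silyl]oxy}benzene-1,3-dicarbaldehyde, via aryllithium 13 (not isolated), via lithium amino alkoxide 14 (not isolated), via ring-lithiated amino alkoxide 15 (not isolated), via dilithium bis(amino alkoxide) 16 (not isolated)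
Conditions: n-BuLi, THF, −78 °C; DMF (1 equiv), −78 °C; s-BuLi, TMEDA, −78 to −40 °C; DMF, −78 °C to rt; 1 M aq. HCl
Reagents that add atoms: N,N-dimethylformamide, CN(C)C=O
Why: Directed ortho-metalation twice in one flask. The first lithiation takes the hydrogen between fluorine and methoxy. After in situ protection as the α-amino alkoxide 14, the second takes the other hydrogen ortho to methoxy, the only remaining position not shielded by the silyl ether.

Step 8
Reactants: 17 4-fluoro-2-methoxy-5-{[tri(propan-2-yl)silyl]oxy}benzene-1,3-dicarbaldehyde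
Product: 18 4-fluoro-5-hydroxy-2-methoxybenzene-1,3-dicarbaldehyde
Conditions: TBAF, AcOH, THF, 0 °C
Reagents that add atoms: none
Why: Buffered fluoride desilylation, as in step 3.

Step 9
Reactants: 18 4-fluoro-5-hydroxy-2-methoxybenzene-1,3-dicarbaldehyde
Product: 19 4-fluoro-2-methoxy-5-(methoxymethoxy)benzene-1,3-dicarbaldehyde
Conditions: MOMCl, iPr2NEt, CH2Cl2, 0 °C
Reagents that add atoms: chloromethyl methyl ether, COCCl
Why: Methoxymethyl protection of the phenol, as in step 5.

Step 10
Reactants: 20 2,6-difluoro-4-hydroxybenzaldehyde
Product: 21 2,6-difluoro-4-(methoxymethoxy)benzaldehyde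
Conditions: MOMCl, iPr2NEt, CH2Cl2, 0 °C
Reagents that add atoms: chloromethyl methyl ether, COCCl
Why: Methoxymethyl protection; it also removes the phenoxide, which would otherwise switch off the fluoride displacement of step 11.

Step 11
Reactants: 21 2,6-difluoro-4-(methoxymethoxy)benzaldehyde
Product: 22 2-fluoro-6-methoxy-4-(methoxymethoxy)benzaldehyde
Conditions: NaOMe (1.0 equiv), MeOH/THF, 0 °C to rt
Reagents that add atoms: sodium methoxide, C[O-].[Na+]
Why: Nucleophilic aromatic substitution of a fluoride ortho to the formyl group; the two fluorides are equivalent, and the first methoxy group deactivates the ring enough to stop at single exchange.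

Step 12
Reactants: 18 4-fluoro-5-hydroxy-2-methoxybenzene-1,3-dicarbaldehyde
Product: 23 3,5-bis(dimethoxymethyl)-2-fluoro-4-methoxyphenol
Conditions: HC(OMe)3, TsOH (cat.), MeOH, rt; Et3N quench
Reagents that add atoms: trimethyl orthoformate, COC(OC)OC; methanol, CO
Why: Acid-catalysed acetalisation of both formyl groups; with the acceptors masked, the ring fluoride is no longer activated and the phenol becomes a clean, more electron-rich nucleophile.

Step 13
Reactants: 23 3,5-bis(dimethoxymethyl)-2-fluoro-4-methoxyphenol; 22 2-fluoro-6-methoxy-4-(methoxymethoxy)benzaldehyde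
Product: 24 2-[3,5-bis(dimethoxymethyl)-2-fluoro-4-methoxyphenoxy]-6-methoxy-4-(methoxymethoxy)benzaldehyde
Conditions: Cs2CO3, DMSO, 110 °C
Reagents that add atoms: none
Why: Nucleophilic aromatic substitution (addition–elimination) ortho to the ring D formyl group. This one weakly activated fluoride is displaced under forcing conditions at a stage where neither partner has an activated ether or a second activated fluoride, so heat can do no harm.

Step 14
Reactants: 24 2-[3,5-bis(dimethoxymethyl)-2-fluoro-4-methoxyphenoxy]-6-methoxy-4-(methoxymethoxy)benzaldehyde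
Product: 25 4-fluoro-5-[2-formyl-3-methoxy-5-(methoxymethoxy)phenoxy]-2-methoxybenzene-1,3-dicarbaldehyde
Conditions: 1 M aq. HCl, THF, 0 °C to rt
Reagents that add atoms: water, O
Why: Chemoselective acetal hydrolysis; benzylic dimethyl acetals ionise far more readily than the aryl methoxymethyl ether, a formaldehyde acetal, so the two ring E formyls return while the ring D phenol stays masked.

Step 15
Reactants: 26 3,4,5-trimethoxyphenol; 10 2-fluoro-5-(methoxymethoxy)benzene-1,3-dicarbaldehyde
Product: 27 rings F–G MOM ether
Conditions: K2CO3, DMF, rt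
Reagents that add atoms: none
Why: Nucleophilic aromatic substitution; the fluoride sits between two formyl groups and is displaced by the unhindered, electron-rich phenoxide at room temperature.

Step 16
Reactants: 27 rings F–G MOM ether
Product: 28 rings F–G phenol
Conditions: 3 M aq. HCl, THF, 50 °C
Reagents that add atoms: none
Why: Acid hydrolysis of the methoxymethyl ether; aldehydes, methyl ethers and the diaryl ether are inert to dilute aqueous acid, and the water-rich medium disfavours condensation of aldehydes or formaldehyde with the electron-rich ring G.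

Step 17
Reactants: 28 rings F–G phenol; 25 4-fluoro-5-[2-formyl-3-methoxy-5-(methoxymethoxy)phenoxy]-2-methoxybenzene-1,3-dicarbaldehyde
Product: 29 tetramer D–G MOM ether
Conditions: K2CO3, DMF, 60 °C
Reagents that add atoms: none
Why: Nucleophilic aromatic substitution at E6, whose fluoride has one formyl ortho and one para; the block brings in rings D and E at once, and the ring D ether already present is on an unactivated carbon.

Step 18
Reactants: 29 tetramer D–G MOM ether
Product: 30 tetramer D–G phenol
Conditions: 3 M aq. HCl, THF, 50 °C
Reagents that add atoms: none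
Why: Acid hydrolysis of the methoxymethyl ether, as in step 16.

Step 19
Reactants: 30 tetramer D–G phenol; 19 4-fluoro-2-methoxy-5-(methoxymethoxy)benzene-1,3-dicarbaldehyde
Product: 31 pentamer C–G MOM ether
Conditions: K2CO3, DMF, 60 °C
Reagents that add atoms: none
Why: Nucleophilic aromatic substitution at C6 by the ring D phenoxide. That phenoxide is para to a formyl group and only moderately nucleophilic, but fluoride on the doubly activated ring should still leave much faster than any aryloxide of the chain, which keeps ether exchange in the background.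

Step 20
Reactants: 31 pentamer C–G MOM ether
Product: 32 pentamer C–G phenol
Conditions: 3 M aq. HCl, THF, 50 °C
Reagents that add atoms: none
Why: Acid hydrolysis of the methoxymethyl ether, as in step 16.

Step 21
Reactants: 32 pentamer C–G phenol; 10 2-fluoro-5-(methoxymethoxy)benzene-1,3-dicarbaldehyde
Product: 33 hexamer B–G MOM ether
Conditions: K2CO3, DMF, 40 °C
Reagents that add atoms: none
Why: Nucleophilic aromatic substitution at B4, a fluoride between two formyl groups, by the ring C phenoxide, which has only one ortho substituent.

Step 22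
Reactants: 33 hexamer B–G MOM ether
Product: 34 hexamer B–G phenol
Conditions: 3 M aq. HCl, THF, 50 °C
Reagents that add atoms: none
Why: Acid hydrolysis of the methoxymethyl ether, as in step 16.

Step 23
Reactants: 34 hexamer B–G phenol; 9 2-fluoro-5-methoxybenzene-1,3-dicarbaldehyde
Product: 35 undecaformyl heptamer
Conditions: K2CO3, DMF, 40 °C
Reagents that add atoms: none
Why: Nucleophilic aromatic substitution at A1 by the unhindered ring B phenoxide; the last ring carries methoxy at A4, so no further unmasking is needed.

Step 24
Reactants: 35 undecaformyl heptamer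
Product: 37 undecaphenol heptamer with seven methyl ethers, via undecaformate 36 (not isolated)
Conditions: mCPBA (excess), CH2Cl2, 0 to 40 °C; Me2S; then HCl, MeOH, rt, argon
Reagents that add atoms: 3-chloroperbenzoic acid, OOC(=O)c1cccc(Cl)c1
Why: Proposed new method: an elevenfold Baeyer–Villiger (Dakin-type) oxidation on one oligo(formylaryl) ether is without precedent in extent; the closest known reactions are peracid oxidations of ortho- or para-alkoxy and -aryloxy benzaldehydes to aryl formates, including rings that carry two formyl groups. At each site the peracid adds to the formyl carbon, and in the Criegee adduct the aryl group migrates to the peroxide oxygen as 3-chlorobenzoate leaves, which gives the aryl formate; the ether oxygens insulate the rings from each other, so the sites should react independently. A formyloxy group is no stronger an acceptor than the formyl group it replaces, so reactivity should not fall off as the oxidation proceeds. The step closes no ring and creates no stereocentre. It needs aryl over hydride migration at all eleven sites: D4 has a coplanar ortho-methoxy and a para-aryloxy donor, whereas the ten formyls on rings A, B, C, E and F depend on ortho or para ether oxygens that are twisted by two neighbours, so these are the slow sites and set the excess of peracid and the time. The water-free, non-nucleophilic medium keeps the products as formates, which peracid does not attack; the excess oxidant is reduced with Me2S before acid methanolysis releases the eleven phenols, so no free phenol meets the oxidant.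

Step 25
Reactants: 37 undecaphenol heptamer with seven methyl ethers
Product: 38 CNP0130704.0
Conditions: BBr3 (excess), CH2Cl2, −78 °C to rt; MeOH, then H2O, argon
Reagents that add atoms: none
Why: Lewis-acid ether cleavage; bromide attacks the methyl carbon of each boron-complexed aryl methyl ether, while the diaryl ethers offer no sp3 carbon and stay intact. The acidic, oxygen-free work-up protects the polyphenol.

## Compound list

1 | 4-fluorophenol | Oc1ccc(F)cc1 | starting material
2 | (4-fluorophenoxy)tri(propan-2-yl)silane | CC(C)[Si](Oc1ccc(F)cc1)(C(C)C)C(C)C | intermediate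
3 | aryllithium: [2-fluoro-5-(triisopropylsilyloxy)phenyl]lithium | [Li]c1cc(O[Si](C(C)C)(C(C)C)C(C)C)ccc1F | intermediate (not isolated)
4 | lithium amino alkoxide: lithium (dimethylamino)[2-fluoro-5-(triisopropylsilyloxy)phenyl]methanolate, racemic | [Li]OC(N(C)C)c1cc(O[Si](C(C)C)(C(C)C)C(C)C)ccc1F | intermediate (not isolated)
5 | ring-lithiated amino alkoxide: lithium (dimethylamino)[2-fluoro-3-lithio-5-(triisopropylsilyloxy)phenyl]methanolate, racemic | [Li]OC(N(C)C)c1cc(O[Si](C(C)C)(C(C)C)C(C)C)cc([Li])c1F | intermediate (not isolated)
6 | dilithium bis(amino alkoxide): dilithium [2-fluoro-5-(triisopropylsilyloxy)-1,3-phenylene]bis[(dimethylamino)methanolate], stereoisomer mixture | [Li]OC(N(C)C)c1cc(O[Si](C(C)C)(C(C)C)C(C)C)cc(C(O[Li])N(C)C)c1F | intermediate (not isolated)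
7 | 2-fluoro-5-{[tri(propan-2-yl)silyl]oxy}benzene-1,3-dicarbaldehyde | CC(C)[Si](Oc1cc(C=O)c(F)c(C=O)c1)(C(C)C)C(C)C | intermediate
8 | 2-fluoro-5-hydroxybenzene-1,3-dicarbaldehyde | Oc1cc(C=O)c(F)c(C=O)c1 | intermediate
9 | 2-fluoro-5-methoxybenzene-1,3-dicarbaldehyde (ring A monomer) | COc1cc(C=O)c(F)c(C=O)c1 | intermediate
10 | 2-fluoro-5-(methoxymethoxy)benzene-1,3-dicarbaldehyde (monomer for rings B and F) | COCOc1cc(C=O)c(F)c(C=O)c1 | intermediate
11 | 2-fluoro-4-methoxyphenol | COc1ccc(O)c(F)c1 | starting material
12 | (2-fluoro-4-methoxyphenoxy)tri(propan-2-yl)silane | COc1ccc(O[Si](C(C)C)(C(C)C)C(C)C)c(F)c1 | intermediate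
13 | aryllithium: [2-fluoro-6-methoxy-3-(triisopropylsilyloxy)phenyl]lithium | COc1ccc(O[Si](C(C)C)(C(C)C)C(C)C)c(F)c1[Li] | intermediate (not isolated)
14 | lithium amino alkoxide: lithium (dimethylamino)[2-fluoro-6-methoxy-3-(triisopropylsilyloxy)phenyl]methanolate, racemic | COc1ccc(O[Si](C(C)C)(C(C)C)C(C)C)c(F)c1C(O[Li])N(C)C | intermediate (not isolated)
15 | ring-lithiated amino alkoxide: lithium (dimethylamino)[2-fluoro-5-lithio-6-methoxy-3-(triisopropylsilyloxy)phenyl]methanolate, racemic | COc1c([Li])cc(O[Si](C(C)C)(C(C)C)C(C)C)c(F)c1C(O[Li])N(C)C | intermediate (not isolated)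
16 | dilithium bis(amino alkoxide): dilithium [4-fluoro-2-methoxy-5-(triisopropylsilyloxy)-1,3-phenylene]bis[(dimethylamino)methanolate], stereoisomer mixture | COc1c(C(O[Li])N(C)C)cc(O[Si](C(C)C)(C(C)C)C(C)C)c(F)c1C(O[Li])N(C)C | intermediate (not isolated)
17 | 4-fluoro-2-methoxy-5-{[tri(propan-2-yl)silyl]oxy}benzene-1,3-dicarbaldehyde | COc1c(C=O)cc(O[Si](C(C)C)(C(C)C)C(C)C)c(F)c1C=O | intermediate
18 | 4-fluoro-5-hydroxy-2-methoxybenzene-1,3-dicarbaldehyde | COc1c(C=O)cc(O)c(F)c1C=O | intermediate
19 | 4-fluoro-2-methoxy-5-(methoxymethoxy)benzene-1,3-dicarbaldehyde (ring C monomer) | COCOc1cc(C=O)c(OC)c(C=O)c1F | intermediate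
20 | 2,6-difluoro-4-hydroxybenzaldehyde | O=Cc1c(F)cc(O)cc1F | starting material
21 | 2,6-difluoro-4-(methoxymethoxy)benzaldehyde | COCOc1cc(F)c(C=O)c(F)c1 | intermediate
22 | 2-fluoro-6-methoxy-4-(methoxymethoxy)benzaldehyde (ring D monomer) | COCOc1cc(F)c(C=O)c(OC)c1 | intermediate
23 | 3,5-bis(dimethoxymethyl)-2-fluoro-4-methoxyphenol | COc1c(C(OC)OC)cc(O)c(F)c1C(OC)OC | intermediate
24 | 2-[3,5-bis(dimethoxymethyl)-2-fluoro-4-methoxyphenoxy]-6-methoxy-4-(methoxymethoxy)benzaldehyde | COCOc1cc(OC)c(C=O)c(Oc2cc(C(OC)OC)c(OC)c(C(OC)OC)c2F)c1 | intermediate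
25 | 4-fluoro-5-[2-formyl-3-methoxy-5-(methoxymethoxy)phenoxy]-2-methoxybenzene-1,3-dicarbaldehyde (block for rings D and E) | COCOc1cc(OC)c(C=O)c(Oc2cc(C=O)c(OC)c(C=O)c2F)c1 | intermediate
26 | 3,4,5-trimethoxyphenol | COc1cc(O)cc(OC)c1OC | starting material
27 | rings F–G MOM ether: 5-(methoxymethoxy)-2-(3,4,5-trimethoxyphenoxy)benzene-1,3-dicarbaldehyde | COCOc1cc(C=O)c(Oc2cc(OC)c(OC)c(OC)c2)c(C=O)c1 | intermediate
28 | rings F–G phenol: 5-hydroxy-2-(3,4,5-trimethoxyphenoxy)benzene-1,3-dicarbaldehyde | Oc1cc(C=O)c(Oc2cc(OC)c(OC)c(OC)c2)c(C=O)c1 | intermediate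
29 | tetramer D–G MOM ether: ring D 1-OMOM, 3-OMe, 4-CHO, 5-O–E1; ring E 3,5-(CHO)2, 4-OMe, 6-O–F1; ring F 3,5-(CHO)2, 4-O–G1; ring G 3,4,5-(OMe)3 | COCOc1cc(OC)c(C=O)c(Oc2cc(C=O)c(OC)c(C=O)c2Oc3cc(C=O)c(Oc4cc(OC)c(OC)c(OC)c4)c(C=O)c3)c1 | intermediate
30 | tetramer D–G phenol: as 29 with D1-OH | Oc1cc(OC)c(C=O)c(Oc2cc(C=O)c(OC)c(C=O)c2Oc3cc(C=O)c(Oc4cc(OC)c(OC)c(OC)c4)c(C=O)c3)c1 | intermediate
31 | pentamer C–G MOM ether: ring C 1-OMOM, 3,5-(CHO)2, 4-OMe, 6-O–D1; rings D to G as in 30 | COCOc1cc(C=O)c(OC)c(C=O)c1Oc2cc(OC)c(C=O)c(Oc3cc(C=O)c(OC)c(C=O)c3Oc4cc(C=O)c(Oc5cc(OC)c(OC)c(OC)c5)c(C=O)c4)c2 | intermediate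
32 | pentamer C–G phenol: as 31 with C1-OH | Oc1cc(C=O)c(OC)c(C=O)c1Oc2cc(OC)c(C=O)c(Oc3cc(C=O)c(OC)c(C=O)c3Oc4cc(C=O)c(Oc5cc(OC)c(OC)c(OC)c5)c(C=O)c4)c2 | intermediate
33 | hexamer B–G MOM ether: ring B 1-OMOM, 3,5-(CHO)2, 4-O–C1; rings C to G as in 32 | COCOc1cc(C=O)c(Oc2cc(C=O)c(OC)c(C=O)c2Oc3cc(OC)c(C=O)c(Oc4cc(C=O)c(OC)c(C=O)c4Oc5cc(C=O)c(Oc6cc(OC)c(OC)c(OC)c6)c(C=O)c5)c3)c(C=O)c1 | intermediate
34 | hexamer B–G phenol: as 33 with B1-OH | Oc1cc(C=O)c(Oc2cc(C=O)c(OC)c(C=O)c2Oc3cc(OC)c(C=O)c(Oc4cc(C=O)c(OC)c(C=O)c4Oc5cc(C=O)c(Oc6cc(OC)c(OC)c(OC)c6)c(C=O)c5)c3)c(C=O)c1 | intermediate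
35 | undecaformyl heptamer: ring A 1-O–B1, 2,6-(CHO)2, 4-OMe; rings B to G as in 34 | COc1cc(C=O)c(Oc2cc(C=O)c(Oc3cc(C=O)c(OC)c(C=O)c3Oc3cc(OC)c(C=O)c(Oc4cc(C=O)c(OC)c(C=O)c4Oc4cc(C=O)c(Oc5cc(OC)c(OC)c(OC)c5)c(C=O)c4)c3)c(C=O)c2)c(C=O)c1 | intermediate
36 | undecaformate heptamer: 35 with every CHO replaced by OCHO | COc1cc(OC=O)c(Oc2cc(OC=O)c(Oc3cc(OC=O)c(OC)c(OC=O)c3Oc3cc(OC)c(OC=O)c(Oc4cc(OC=O)c(OC)c(OC=O)c4Oc4cc(OC=O)c(Oc5cc(OC)c(OC)c(OC)c5)c(OC=O)c4)c3)c(OC=O)c2)c(OC=O)c1 | intermediate (not isolated)
37 | undecaphenol heptamer with seven methyl ethers: 35 with every CHO replaced by OH | COc1cc(O)c(Oc2cc(O)c(Oc3cc(O)c(OC)c(O)c3Oc3cc(OC)c(O)c(Oc4cc(O)c(OC)c(O)c4Oc4cc(O)c(Oc5cc(OC)c(OC)c(OC)c5)c(O)c4)c3)c(O)c2)c(O)c1 | intermediate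
38 | CNP0130704.0: 37 with every OMe replaced by OH | Oc1cc(O)c(Oc2cc(O)c(Oc3cc(O)c(O)c(O)c3Oc3cc(O)c(O)c(Oc4cc(O)c(O)c(O)c4Oc4cc(O)c(Oc5cc(O)c(O)c(O)c5)c(O)c4)c3)c(O)c2)c(O)c1 | target

## Step count and least certain steps

Total: 25 steps. Longest linear sequence: 15 steps (1 to 38 through 2, 7, 8, 10, 27 and 28, or equally 11 to 38 through 12, 17, 18, 23, 24 and 25).

Step 24 (key step). The most likely failure is hydride migration competing with aryl migration at the ten sites that have only twisted ether donors, which would give carboxylic acids. Incomplete conversion would leave inseparable mixtures of partly oxidised chains, and premature loss of formate would expose phenols to the peracid. Slow electrophilic oxidation of the electron-rich ring G is a further risk. The fallback removes the hydrogen that can migrate. Setting out from 35, MeMgBr (THF, −78 to 0 °C) adds to all eleven formyl groups and gives the undeca(1-hydroxyethyl) heptamer F1 as a mixture of diastereomers. Dess–Martin periodinane oxidises it to the undecaacetyl heptamer F2. Peracid (mCPBA with CF3CO2H, CH2Cl2) converts F2 into the undecaacetate heptamer F3 by Baeyer–Villiger oxidation of aryl methyl ketones, where methyl migration does not compete. Acid methanolysis of F3 returns to the route at 37.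

Step 2. The second metalation has to occur on a species that already carries a lithium alkoxide. It may stay incomplete, or the ortho-fluoro aryllithium may lose lithium fluoride if the temperature rises, leading to aryne-derived material. The fallback isolates the stages. From 2, one lithiation and formylation with aqueous work-up gives 2-fluoro-5-{[tri(propan-2-yl)silyl]oxy}benzaldehyde F4. Ethylene glycol and TsOH convert it into 2-(2-fluoro-5-{[tri(propan-2-yl)silyl]oxy}phenyl)-1,3-dioxolane F5. s-BuLi then DMF give 3-(1,3-dioxolan-2-yl)-2-fluoro-5-{[tri(propan-2-yl)silyl]oxy}benzaldehyde F6. Dilute aqueous acid removes the acetal and returns to the route at 7.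

Step 7. The second metalation is directed only by a methoxy group that is crowded by the neighbouring amino alkoxide. Slow or misdirected deprotonation would leave the monoaldehyde. The fallback makes that carbon–carbon bond by electrophilic substitution instead. From 12, Rieche formylation (Cl2CHOMe, TiCl4, CH2Cl2, −78 to 0 °C) ortho to methoxy and para to fluorine gives 4-fluoro-2-methoxy-5-{[tri(propan-2-yl)silyl]oxy}benzaldehyde F7. Ethylene glycol and TsOH give 2-(4-fluoro-2-methoxy-5-{[tri(propan-2-yl)silyl]oxy}phenyl)-1,3-dioxolane F8. n-BuLi removes the hydrogen between fluorine and methoxy, and DMF gives 3-(1,3-dioxolan-2-yl)-6-fluoro-2-methoxy-5-{[tri(propan-2-yl)silyl]oxy}benzaldehyde F9. Aqueous acid returns to the route at 17.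

Step 13. Displacement of the weakly activated fluoride may be too slow, so that the aldehyde is consumed by base-induced disproportionation with traces of water during long heating. The fallback reverses the order of the two displacements on ring D. From 23 and the more reactive difluoride 21 (K2CO3, DMF, 60 °C) it gives 2-[3,5-bis(dimethoxymethyl)-2-fluoro-4-methoxyphenoxy]-6-fluoro-4-(methoxymethoxy)benzaldehyde F10. NaOMe (MeOH/THF, rt) then exchanges the remaining ring D fluoride; this is safe because the ring E fluoride is unactivated while its formyls are acetals. The sequence returns to the route at 24.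

Step 25. Demethylation of the methoxy groups flanked by two oxygens may lag behind. The free polyphenol may also be lost by air oxidation during isolation and chromatography. The fallback isolates a stable derivative. From 37, after the BBr3 treatment and methanol quench, the crude material is acetylated without isolation (Ac2O, pyridine) to the octadecaacetate of the target F11. F11 can be purified on silica and checked for completeness of demethylation. Acid methanolysis under argon (HCl, MeOH) returns to the route at 38.

## Further compounds

F1 | step 24 | undeca(1-hydroxyethyl) heptamer: 35 with every CHO replaced by CH(OH)CH3, mixture of diastereomers | COc1cc(C(C)O)c(Oc2cc(C(C)O)c(Oc3cc(C(C)O)c(OC)c(C(C)O)c3Oc3cc(OC)c(C(C)O)c(Oc4cc(C(C)O)c(OC)c(C(C)O)c4Oc4cc(C(C)O)c(Oc5cc(OC)c(OC)c(OC)c5)c(C(C)O)c4)c3)c(C(C)O)c2)c(C(C)O)c1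
F2 | step 24 | undecaacetyl heptamer: 35 with every CHO replaced by COCH3 | COc1cc(C(C)=O)c(Oc2cc(C(C)=O)c(Oc3cc(C(C)=O)c(OC)c(C(C)=O)c3Oc3cc(OC)c(C(C)=O)c(Oc4cc(C(C)=O)c(OC)c(C(C)=O)c4Oc4cc(C(C)=O)c(Oc5cc(OC)c(OC)c(OC)c5)c(C(C)=O)c4)c3)c(C(C)=O)c2)c(C(C)=O)c1
F3 | step 24 | undecaacetate heptamer: 35 with every CHO replaced by OCOCH3 | COc1cc(OC(C)=O)c(Oc2cc(OC(C)=O)c(Oc3cc(OC(C)=O)c(OC)c(OC(C)=O)c3Oc3cc(OC)c(OC(C)=O)c(Oc4cc(OC(C)=O)c(OC)c(OC(C)=O)c4Oc4cc(OC(C)=O)c(Oc5cc(OC)c(OC)c(OC)c5)c(OC(C)=O)c4)c3)c(OC(C)=O)c2)c(OC(C)=O)c1
F4 | step 2 | 2-fluoro-5-{[tri(propan-2-yl)silyl]oxy}benzaldehyde | O=Cc1cc(O[Si](C(C)C)(C(C)C)C(C)C)ccc1F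
F5 | step 2 | 2-(2-fluoro-5-{[tri(propan-2-yl)silyl]oxy}phenyl)-1,3-dioxolane | Fc1ccc(O[Si](C(C)C)(C(C)C)C(C)C)cc1C1OCCO1
F6 | step 2 | 3-(1,3-dioxolan-2-yl)-2-fluoro-5-{[tri(propan-2-yl)silyl]oxy}benzaldehyde | O=Cc1cc(O[Si](C(C)C)(C(C)C)C(C)C)cc(C2OCCO2)c1F
F7 | step 7 | 4-fluoro-2-methoxy-5-{[tri(propan-2-yl)silyl]oxy}benzaldehyde | COc1cc(F)c(O[Si](C(C)C)(C(C)C)C(C)C)cc1C=O
F8 | step 7 | 2-(4-fluoro-2-methoxy-5-{[tri(propan-2-yl)silyl]oxy}phenyl)-1,3-dioxolane | COc1cc(F)c(O[Si](C(C)C)(C(C)C)C(C)C)cc1C1OCCO1
F9 | step 7 | 3-(1,3-dioxolan-2-yl)-6-fluoro-2-methoxy-5-{[tri(propan-2-yl)silyl]oxy}benzaldehyde | COc1c(C=O)c(F)c(O[Si](C(C)C)(C(C)C)C(C)C)cc1C1OCCO1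
F10 | step 13 | 2-[3,5-bis(dimethoxymethyl)-2-fluoro-4-methoxyphenoxy]-6-fluoro-4-(methoxymethoxy)benzaldehyde | COCOc1cc(F)c(C=O)c(Oc2cc(C(OC)OC)c(OC)c(C(OC)OC)c2F)c1
F11 | step 25 | octadecaacetate of the target: 38 with every OH replaced by OCOCH3 | CC(=O)Oc1cc(OC(C)=O)c(Oc2cc(OC(C)=O)c(Oc3cc(OC(C)=O)c(OC(C)=O)c(OC(C)=O)c3Oc3cc(OC(C)=O)c(OC(C)=O)c(Oc4cc(OC(C)=O)c(OC(C)=O)c(OC(C)=O)c4Oc4cc(OC(C)=O)c(Oc5cc(OC(C)=O)c(OC(C)=O)c(OC(C)=O)c5)c(OC(C)=O)c4)c3)c(OC(C)=O)c2)c(OC(C)=O)c1
A1 | alternative 1 | dimethyl 2-[4-(benzyloxy)-3,5-dimethoxyphenoxy]propanedioate | COC(=O)C(Oc1cc(OC)c(OCc2ccccc2)c(OC)c1)C(=O)OC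
A2 | alternative 1 | dimethyl 3-oxopentanedioate | COC(=O)CC(=O)CC(=O)OC
A3 | alternative 1 | dimethyl 5-[4-(benzyloxy)-3,5-dimethoxyphenoxy]-2,4,6-trihydroxybenzene-1,3-dicarboxylate | COC(=O)c1c(O)c(C(=O)OC)c(O)c(Oc2cc(OC)c(OCc3ccccc3)c(OC)c2)c1O
A4 | alternative 2 | 4-{(Z)-2-[2,6-dimethoxy-4-(2,4,6-trimethoxyphenoxy)phenoxy]ethenyl}-4-hydroxy-2,3-dimethoxycyclobut-2-en-1-one, racemic | COC1=C(OC)C(O)(/C=C\Oc2c(OC)cc(Oc3c(OC)cc(OC)cc3OC)cc2OC)C1=O
A5 | alternative 2 | 5-[2,6-dimethoxy-4-(2,4,6-trimethoxyphenoxy)phenoxy]-2,3-dimethoxybenzene-1,4-diol | COc1c(O)cc(Oc2c(OC)cc(Oc3c(OC)cc(OC)cc3OC)cc2OC)c(O)c1OC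
A6 | alternative 3 | 2,4,6-trifluorobenzaldehyde | O=Cc1c(F)cc(F)cc1F
A7 | alternative 3 | heptameric 2-aryloxy-4-aryloxy-6-fluorobenzaldehyde: ring D as 2-fluorobenzaldehyde with the A8 aryloxy group para and the A9 aryloxy group ortho to the formyl group | COc1cc(OC)c(Oc2cc(OC)c(Oc3cc(OC)c(OC)c(OC)c3Oc3cc(F)c(C=O)c(Oc4cc(OC)c(OC)c(OC)c4Oc4cc(OC)c(Oc5cc(OC)c(OC)c(OC)c5)c(OC)c4)c3)c(OC)c2)c(OC)c1
A8 | alternative 3 | arm A–B–C: 6-[2,6-dimethoxy-4-(2,4,6-trimethoxyphenoxy)phenoxy]-2,3,4-trimethoxyphenol | COc1cc(OC)c(Oc2cc(OC)c(Oc3cc(OC)c(OC)c(OC)c3O)c(OC)c2)c(OC)c1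
A9 | alternative 3 | arm E–F–G: 2-[3,5-dimethoxy-4-(3,4,5-trimethoxyphenoxy)phenoxy]-3,4,5-trimethoxyphenol | COc1cc(O)c(Oc2cc(OC)c(Oc3cc(OC)c(OC)c(OC)c3)c(OC)c2)c(OC)c1OC
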